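**Assumption:** the target is read as epicatechin-(4β→8)-epifisetinidol-(4β→8)-catechin (upper unit 2R,3R,4R; middle unit 2R,3R,4R; lower unit 2R,3S), and the phosphoramidite antipode in step 5 is the one that gives the (1S,2R) adduct, to be confirmed on the first run.

## Retrosynthetic overview

1. Both outer units are bought ((−)-epicatechin, (+)-catechin); both interflavan C4–C8 bonds are cut to a flavan-4-yl cation and a ring A carbon, and each new C4 centre is set trans to its neighbouring 3-OH by the substrate.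
2. Only the middle unit is built: its ring C is cut at O1–C8a and at C2–C3, giving 3,4-bis(benzyloxy)benzaldehyde (C2 and O1) and an ArCH2CH(Bpin)2 gem-diboronate (C3, C4, ring A) with iodine on C8a.
3. Enabling feature: in the middle unit C3 is a carbinol carbon between benzylic C2 and the C4 methylene, and O1 bridges C2 to aromatic C8a, ortho to C4a of ring A. Carrying the C3 oxygen as boron makes C3 a boron-stabilised nucleophile for the aldehyde carbon and leaves the aldehyde oxygen as the alkoxide that arylates at C8a.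
4. Ring order: ring C of the middle unit is the only ring formed (step 5, C2 and C3 set by catalysis). Then come C4 oxidation, bromine blocking (C6 of the middle unit; C6 and C8 of the upper unit), upper-to-middle coupling (hard activation), middle-to-lower coupling (soft activation of a C4 thioether), and one hydrogenolysis that removes eleven benzyl groups and three bromines.

Key step: step 5

## Route

Step 1
Reactants: 1 4-hydroxy-2-iodobenzaldehyde
Product: 2 4-(benzyloxy)-2-iodobenzaldehyde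
Conditions: BnBr, K2CO3, DMF, rt
Reagents that add atoms: benzyl bromide, BrCc1ccccc1
Why: Williamson ether synthesis on the only acidic OH should protect the future 7-OH of the middle unit as a benzyl ether that survives until the final hydrogenolysis.

Step 2
Reactants: 2 4-(benzyloxy)-2-iodobenzaldehyde
Product: 3 [4-(benzyloxy)-2-iodophenyl]methanol
Conditions: NaBH4, MeOH/THF, 0 °C
Reagents that add atoms: none
Why: Borohydride reduction of the aldehyde should leave the aryl iodide and the benzyl ether untouched.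

Step 3
Reactants: 3 [4-(benzyloxy)-2-iodophenyl]methanol
Product: 4 4-(benzyloxy)-1-(bromomethyl)-2-iodobenzene
Conditions: PBr3, CH2Cl2, 0 °C, used crude
Reagents that add atoms: phosphorus tribromide, BrP(Br)Br
Why: Deoxybromination of an electron-rich benzylic alcohol is fast at 0 °C and should give the benzylic bromide needed for C-alkylation.

Step 4
Reactants: 4 4-(benzyloxy)-1-(bromomethyl)-2-iodobenzene; 5 bis(4,4,5,5-tetramethyl-1,3,2-dioxaborolan-2-yl)methane
Product: 6 2,2'-{2-[4-(benzyloxy)-2-iodophenyl]ethane-1,1-diyl}bis(4,4,5,5-tetramethyl-1,3,2-dioxaborolane)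
Conditions: 5, lithium 2,2,6,6-tetramethylpiperidide, THF, 0 °C; then 4, 0 °C → rt
Reagents that add atoms: none
Why: Deprotonative SN2 alkylation of the doubly boron-stabilised carbanion of 5 with a benzylic bromide should give the gem-diboronate; the hindered amide base does not attack the aryl iodide.

Step 5
Reactants: 6 2,2'-{2-[4-(benzyloxy)-2-iodophenyl]ethane-1,1-diyl}bis(4,4,5,5-tetramethyl-1,3,2-dioxaborolane); 7 3,4-bis(benzyloxy)benzaldehyde
Product: 10 (2R,3R)-7-(benzyloxy)-2-[3,4-bis(benzyloxy)phenyl]-3,4-dihydro-2H-chromen-3-ol (7,3',4'-tri-O-benzyl-epifisetinidol), via copper alkoxide of the syn-hydroxyboronate 8 (not isolated), via cis-3-borylflavan 9 (not isolated)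
Conditions: Cu(NCMe)4PF6 (10 mol %), BINOL-derived phosphoramidite (12 mol %), LiOC(CH3)2C2H5 (1.3 equiv), THF, 22 °C; then 3,4,7,8-tetramethyl-1,10-phenanthroline (20 mol %), 50 °C; then 30% H2O2, pH 7 buffer, 0 °C
Reagents that add atoms: hydrogen peroxide, OO
Why: Proposed new method: alkoxide-triggered boron-to-copper transmetalation of 6 gives a chiral α-boryl alkylcopper that adds to aldehyde 7 (C2–C3 bond), and the resulting monovalent copper alkoxide 8, held next to the ortho C8a–I bond, undergoes oxidative addition and C–O reductive elimination (O1–C8a bond) before buffered H2O2 turns C3–B into C3–OH with retention. The closest known reaction types are the copper-catalysed enantio- and syn-selective 1,2-addition of 1,1-diborylalkanes to aryl aldehydes and the copper-catalysed intramolecular Ullmann etherification of aliphatic alcohols with aryl iodides; their merger on one copper centre in one flask is what is new. Ring C closes as a six-membered ring by C(sp2)–O reductive elimination from a seven-membered oxacupracycle, formally a 6-exo attack of O1 on C8a. C2 and C3 are both created in the addition: their absolute sense comes from the phosphoramidite-bound copper and their syn relation (2,3-cis after closure) from the ordered addition transition state, and neither is touched by the etherification or the oxidation. The step needs O1, not a C3 oxygen, to arylate, and needs the β-boryl alkoxide not to collapse by B–O syn-elimination; the first is secured because C3 still carries boron (no five-membered closure is possible), the second because the alkoxide stays on copper and, once ring C is closed, the cis arrangement keeps the C3–B bond gauche to the C2–O1 bond.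

Step 6
Reactants: 10 (2R,3R)-7-(benzyloxy)-2-[3,4-bis(benzyloxy)phenyl]-3,4-dihydro-2H-chromen-3-ol
Product: 11 (2R,3R,4S)-7-(benzyloxy)-2-[3,4-bis(benzyloxy)phenyl]-4-(2-ethoxyethoxy)-3,4-dihydro-2H-chromen-3-ol (4β ether, 3,4-trans)
Conditions: DDQ, 2-ethoxyethanol, CH2Cl2, rt
Reagents that add atoms: 2-ethoxyethanol, CCOCCO
Why: DDQ benzylic oxidation (hydride abstraction from C4, whose cation is stabilised by the para 7-benzyloxy group and by O1) followed by capture of the alcohol anti to the 3-OH should give the 4β ether, as with benzylated catechins.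

Step 7
Reactants: 11 (2R,3R,4S)-7-(benzyloxy)-2-[3,4-bis(benzyloxy)phenyl]-4-(2-ethoxyethoxy)-3,4-dihydro-2H-chromen-3-ol
Product: 12 (2R,3R,4S)-7-(benzyloxy)-2-[3,4-bis(benzyloxy)phenyl]-6-bromo-4-(2-ethoxyethoxy)-3,4-dihydro-2H-chromen-3-ol
Conditions: NBS (1.0 equiv), CH2Cl2, −40 → 0 °C
Reagents that add atoms: N-bromosuccinimide, BrN1C(=O)CCC1=O
Why: Electrophilic aromatic bromination should go to C6 of ring A (para to O1, ortho to the 7-benzyloxy group, less hindered than C8), which blocks the position that would otherwise compete with C8 in step 12.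

Step 8
Reactants: 12 (2R,3R,4S)-7-(benzyloxy)-2-[3,4-bis(benzyloxy)phenyl]-6-bromo-4-(2-ethoxyethoxy)-3,4-dihydro-2H-chromen-3-ol
Product: 13 (2R,3S,4S)-7-(benzyloxy)-2-[3,4-bis(benzyloxy)phenyl]-6-bromo-4-[(2,6-dimethylphenyl)sulfanyl]-3,4-dihydro-2H-chromen-3-ol (4β thioether)
Conditions: 2,6-dimethylbenzenethiol, BF3·OEt2 (0.3 equiv), CH2Cl2, −78 → −30 °C
Reagents that add atoms: 2,6-dimethylbenzenethiol, Cc1cccc(C)c1S
Why: Lewis-acid SN1 exchange at C4 (thiol attack anti to the 3-OH, 4β) should install a leaving group that is inert to hard Lewis acids and can be activated later by a soft thiophile (orthogonal activation).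

Step 9
Reactants: 14 (−)-epicatechin
Product: 15 (2R,3R)-5,7-bis(benzyloxy)-2-[3,4-bis(benzyloxy)phenyl]-3,4-dihydro-2H-chromen-3-ol (5,7,3',4'-tetra-O-benzyl-epicatechin)
Conditions: BnBr, K2CO3, DMF, rt
Reagents that add atoms: benzyl bromide, BrCc1ccccc1
Why: Williamson ether synthesis should benzylate the four phenols and leave the aliphatic 3-OH free.

Step 10
Reactants: 15 5,7,3',4'-tetra-O-benzyl-epicatechin
Product: 16 (2R,3R)-5,7-bis(benzyloxy)-2-[3,4-bis(benzyloxy)phenyl]-6,8-dibromo-3,4-dihydro-2H-chromen-3-ol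
Conditions: NBS (2.1 equiv), CH2Cl2, 0 °C → rt
Reagents that add atoms: N-bromosuccinimide, BrN1C(=O)CCC1=O
Why: Electrophilic bromination of the phloroglucinol-type ring A at C8 and then C6 should cap both nucleophilic carbons, so that this unit cannot condense with itself once it is ionised.

Step 11
Reactants: 16 6,8-dibromo-5,7,3',4'-tetra-O-benzyl-epicatechin
Product: 17 (2R,3R,4S)-5,7-bis(benzyloxy)-2-[3,4-bis(benzyloxy)phenyl]-6,8-dibromo-4-(2-ethoxyethoxy)-3,4-dihydro-2H-chromen-3-ol (4β ether)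
Conditions: DDQ, 2-ethoxyethanol, CH2Cl2, rt
Reagents that add atoms: 2-ethoxyethanol, CCOCCO
Why: DDQ benzylic oxidation at C4 of a 5,7-dioxygenated flavan-3-ol and capture of the alcohol anti to the 3-OH is the standard way to make the 4β-alkoxy electrophile.

Step 12
Reactants: 17 6,8-dibromo-4β-(2-ethoxyethoxy)-5,7,3',4'-tetra-O-benzyl-epicatechin (1.5 equiv); 13 4β-arylthio middle unit
Product: 18 [6,8-dibromo-5,7,3',4'-tetra-O-benzyl-epicatechin]-(4β→8)-[6-bromo-7,3',4'-tri-O-benzyl-4β-(2,6-dimethylphenylsulfanyl)-epifisetinidol]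
Conditions: Me3SiOTf (0.2 equiv), 4 Å MS, CH2Cl2, −78 → −30 °C
Reagents that add atoms: none
Why: Friedel–Crafts-type interflavan coupling: the hard Lewis acid ionises only the C4 ether of 17, and the cation is attacked by C8 of ring A of 13 (its only free oxygen-activated carbon, C6 being brominated) anti to the 3-OH of the 2,3-cis electrophile, which should set the upper C4 as 4β.

Step 13
Reactants: 19 (+)-catechin
Product: 20 (2R,3S)-5,7-bis(benzyloxy)-2-[3,4-bis(benzyloxy)phenyl]-3,4-dihydro-2H-chromen-3-ol (5,7,3',4'-tetra-O-benzyl-catechin)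
Conditions: BnBr, K2CO3, DMF, rt
Reagents that add atoms: benzyl bromide, BrCc1ccccc1
Why: Williamson ether synthesis should benzylate the four phenols only.

Step 14
Reactants: 18 protected upper–middle dimer with C4 thioether; 20 5,7,3',4'-tetra-O-benzyl-catechin (3 equiv)
Product: 21 [6,8-dibromo-5,7,3',4'-tetra-O-benzyl-epicatechin]-(4β→8)-[6-bromo-7,3',4'-tri-O-benzyl-epifisetinidol]-(4β→8)-[5,7,3',4'-tetra-O-benzyl-catechin]
Conditions: I2, Ag2O, 4 Å MS, CH2Cl2, −78 → 0 °C
Reagents that add atoms: none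
Why: Soft thiophilic activation of the arylthio group gives the C4 cation of the middle unit, and Friedel–Crafts attack by C8 of the benzylated catechin (more reactive than its C6) anti to the 3-OH and to the 2-aryl group of the 2,3-cis unit should set the middle C4 as 4β.

Step 15
Reactants: 21 fully protected tribromo trimer
Product: 22 epicatechin-(4β→8)-epifisetinidol-(4β→8)-catechin (target)
Conditions: H2 (1 atm), Pd(OH)2/C, Et3N, THF/MeOH/H2O, rt
Reagents that add atoms: none
Why: Catalytic hydrogenolysis should cleave the eleven benzyl ethers and, with Et3N as HBr acceptor, the three aryl C–Br bonds in one operation without touching the pyran C2–O1 bonds or any stereocentre.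

## Compound list

1 | 4-hydroxy-2-iodobenzaldehyde | O=Cc1ccc(O)cc1I | starting material
2 | 4-(benzyloxy)-2-iodobenzaldehyde | O=Cc1ccc(OCc2ccccc2)cc1I | intermediate
3 | [4-(benzyloxy)-2-iodophenyl]methanol | OCc1ccc(OCc2ccccc2)cc1I | intermediate
4 | 4-(benzyloxy)-1-(bromomethyl)-2-iodobenzene | BrCc1ccc(OCc2ccccc2)cc1I | intermediate
5 | bis(4,4,5,5-tetramethyl-1,3,2-dioxaborolan-2-yl)methane | CC1(C)OB(CB2OC(C)(C)C(C)(C)O2)OC1(C)C | starting material
6 | 2,2'-{2-[4-(benzyloxy)-2-iodophenyl]ethane-1,1-diyl}bis(4,4,5,5-tetramethyl-1,3,2-dioxaborolane) | CC1(C)OB(OC1(C)C)C(Cc1ccc(OCc2ccccc2)cc1I)B1OC(C)(C)C(C)(C)O1 | intermediate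
7 | 3,4-bis(benzyloxy)benzaldehyde | O=Cc1ccc(OCc2ccccc2)c(OCc2ccccc2)c1 | starting material
8 | monovalent copper alkoxide of (1S,2R)-1-[3,4-bis(benzyloxy)phenyl]-3-[4-(benzyloxy)-2-iodophenyl]-2-(4,4,5,5-tetramethyl-1,3,2-dioxaborolan-2-yl)propan-1-ol (syn) | CC1(C)OB(OC1(C)C)[C@H](Cc1ccc(OCc2ccccc2)cc1I)[C@H](O[Cu])c1ccc(OCc2ccccc2)c(OCc2ccccc2)c1 | intermediate
9 | 2-{(2S,3R)-7-(benzyloxy)-2-[3,4-bis(benzyloxy)phenyl]-3,4-dihydro-2H-chromen-3-yl}-4,4,5,5-tetramethyl-1,3,2-dioxaborolane (2,3-cis) | CC1(C)OB(OC1(C)C)[C@@H]1Cc2ccc(OCc3ccccc3)cc2O[C@@H]1c1ccc(OCc2ccccc2)c(OCc2ccccc2)c1 | intermediate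
10 | (2R,3R)-7-(benzyloxy)-2-[3,4-bis(benzyloxy)phenyl]-3,4-dihydro-2H-chromen-3-ol (7,3',4'-tri-O-benzyl-epifisetinidol) | O[C@@H]1Cc2ccc(OCc3ccccc3)cc2O[C@@H]1c1ccc(OCc2ccccc2)c(OCc2ccccc2)c1 | intermediate
11 | (2R,3R,4S)-7-(benzyloxy)-2-[3,4-bis(benzyloxy)phenyl]-4-(2-ethoxyethoxy)-3,4-dihydro-2H-chromen-3-ol (4β, 3,4-trans) | c1ccccc1COc1ccc2c(c1)O[C@H](c1ccc(OCc3ccccc3)c(OCc3ccccc3)c1)[C@H](O)[C@H]2OCCOCC | intermediate
12 | (2R,3R,4S)-7-(benzyloxy)-2-[3,4-bis(benzyloxy)phenyl]-6-bromo-4-(2-ethoxyethoxy)-3,4-dihydro-2H-chromen-3-ol | c1ccccc1COc1c(Br)cc2c(c1)O[C@H](c1ccc(OCc3ccccc3)c(OCc3ccccc3)c1)[C@H](O)[C@H]2OCCOCC | intermediate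
13 | (2R,3S,4S)-7-(benzyloxy)-2-[3,4-bis(benzyloxy)phenyl]-6-bromo-4-[(2,6-dimethylphenyl)sulfanyl]-3,4-dihydro-2H-chromen-3-ol (4β) | c1ccccc1COc1c(Br)cc2c(c1)O[C@H](c1ccc(OCc3ccccc3)c(OCc3ccccc3)c1)[C@H](O)[C@H]2Sc1c(C)cccc1C | intermediate
14 | (−)-epicatechin | O[C@@H]1Cc2c(O)cc(O)cc2O[C@@H]1c1ccc(O)c(O)c1 | starting material
15 | (2R,3R)-5,7-bis(benzyloxy)-2-[3,4-bis(benzyloxy)phenyl]-3,4-dihydro-2H-chromen-3-ol | O[C@@H]1Cc2c(OCc3ccccc3)cc(OCc3ccccc3)cc2O[C@@H]1c1ccc(OCc2ccccc2)c(OCc2ccccc2)c1 | intermediate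
16 | (2R,3R)-5,7-bis(benzyloxy)-2-[3,4-bis(benzyloxy)phenyl]-6,8-dibromo-3,4-dihydro-2H-chromen-3-ol | O[C@@H]1Cc2c(OCc3ccccc3)c(Br)c(OCc3ccccc3)c(Br)c2O[C@@H]1c1ccc(OCc2ccccc2)c(OCc2ccccc2)c1 | intermediate
17 | (2R,3R,4S)-5,7-bis(benzyloxy)-2-[3,4-bis(benzyloxy)phenyl]-6,8-dibromo-4-(2-ethoxyethoxy)-3,4-dihydro-2H-chromen-3-ol (4β) | c1ccccc1COc1c(Br)c(OCc3ccccc3)c2c(c1Br)O[C@H](c1ccc(OCc3ccccc3)c(OCc3ccccc3)c1)[C@H](O)[C@H]2OCCOCC | intermediate
18 | [6,8-dibromo-5,7,3',4'-tetra-O-benzyl-epicatechin]-(4β→8)-[6-bromo-7,3',4'-tri-O-benzyl-4β-(2,6-dimethylphenylsulfanyl)-epifisetinidol] | c1ccccc1COc1c(Br)c(OCc3ccccc3)c2c(c1Br)O[C@H](c1ccc(OCc3ccccc3)c(OCc3ccccc3)c1)[C@H](O)[C@H]2c1c(OCc3ccccc3)c(Br)cc2c1O[C@H](c1ccc(OCc3ccccc3)c(OCc3ccccc3)c1)[C@H](O)[C@H]2Sc1c(C)cccc1C | intermediate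
19 | (+)-catechin | O[C@H]1Cc2c(O)cc(O)cc2O[C@@H]1c1ccc(O)c(O)c1 | starting material
20 | (2R,3S)-5,7-bis(benzyloxy)-2-[3,4-bis(benzyloxy)phenyl]-3,4-dihydro-2H-chromen-3-ol | O[C@H]1Cc2c(OCc3ccccc3)cc(OCc3ccccc3)cc2O[C@@H]1c1ccc(OCc2ccccc2)c(OCc2ccccc2)c1 | intermediate
21 | [6,8-dibromo-5,7,3',4'-tetra-O-benzyl-epicatechin]-(4β→8)-[6-bromo-7,3',4'-tri-O-benzyl-epifisetinidol]-(4β→8)-[5,7,3',4'-tetra-O-benzyl-catechin] | c1ccccc1COc1c(Br)c(OCc3ccccc3)c2c(c1Br)O[C@H](c1ccc(OCc3ccccc3)c(OCc3ccccc3)c1)[C@H](O)[C@H]2c1c(OCc3ccccc3)c(Br)cc2c1O[C@H](c1ccc(OCc3ccccc3)c(OCc3ccccc3)c1)[C@H](O)[C@H]2c1c(OCc3ccccc3)cc(OCc3ccccc3)c2c1O[C@H](c1ccc(OCc3ccccc3)c(OCc3ccccc3)c1)[C@@H](O)C2 | intermediate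
22 | epicatechin-(4β→8)-epifisetinidol-(4β→8)-catechin | Oc1cc(O)c2c(c1)O[C@H](c1ccc(O)c(O)c1)[C@H](O)[C@H]2c1c(O)ccc2c1O[C@H](c1ccc(O)c(O)c1)[C@H](O)[C@H]2c1c(O)cc(O)c2c1O[C@H](c1ccc(O)c(O)c1)[C@@H](O)C2 | target

## Step count and risks

Total step count: 15. Longest linear sequence: 11 steps (steps 1–8, 12, 14, 15).

**Step 5 (key step).** The copper-bound alkoxide may be transferred to boron or lose B–O by syn-elimination before it arylates, and the ligand change may stall copper turnover in the etherification. The fallback makes the same two bonds by the two known reactions in separate flasks. From 6 and 7, the copper-catalysed 1,2-addition alone (same catalyst, 22 °C, aqueous work-up) should give (1S,2R)-1-[3,4-bis(benzyloxy)phenyl]-3-[4-(benzyloxy)-2-iodophenyl]-2-(4,4,5,5-tetramethyl-1,3,2-dioxaborolan-2-yl)propan-1-ol F1. A palladium-catalysed intramolecular aryl etherification (Pd(OAc)2, 2-(di-tert-butylphosphino)-1,1'-binaphthyl, Cs2CO3, toluene, 50 °C), in which boron still masks the C3 oxygen, should then close ring C. The fallback comes back to the route at 9, which is oxidised to 10 as in step 5.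

**Step 12.** Ring A of the 5-deoxy unit is only doubly activated and C8 is flanked on both sides, so attack may be slow. The electrophile may then eliminate to a flav-3-ene, the catechol-type ring B may be alkylated, or the C4 thioether of the nucleophile may be ionised prematurely. The fallback changes the order of the two couplings so that no thioether is needed and the weak nucleophile meets a large excess of the cheap electrophile last. It sets out from 12, which is coupled with 20 (Me3SiOTf, CH2Cl2, −78 °C) to give [6-bromo-7,3',4'-tri-O-benzyl-epifisetinidol]-(4β→8)-[5,7,3',4'-tetra-O-benzyl-catechin] F2. NBS then caps the only remaining phloroglucinol-type carbon to give the C6-brominated lower-unit dimer F3. Coupling of 17 with F3 (Me3SiOTf) at the one free oxygen-activated carbon should give the tetrabromo protected trimer F4. Hydrogenolysis as in step 15 comes back to the route at 22.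

**Step 6.** Without a 5-oxygen the C4 cation is less stabilised, so hydride abstraction at C4 may be slow and abstraction of the C2 hydride (activated by ring B and O1) or over-oxidation to a flavene may compete. The fallback replaces hydride abstraction by a quinone with ligand-transfer acetoxylation. It sets out from 10: Pb(OAc)4 in benzene (benzylic acetoxylation, known for flavans that lack a 5-oxygen) should give the 4β-acetate of 10 F5. NBS bromination at C6 gives the 6-bromo-4β-acetate F6. BF3·OEt2-mediated exchange of the acetate with 2,6-dimethylbenzenethiol comes back to the route at 13.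

## Further compounds

F1 | step 5 | (1S,2R)-1-[3,4-bis(benzyloxy)phenyl]-3-[4-(benzyloxy)-2-iodophenyl]-2-(4,4,5,5-tetramethyl-1,3,2-dioxaborolan-2-yl)propan-1-ol | CC1(C)OB(OC1(C)C)[C@H](Cc1ccc(OCc2ccccc2)cc1I)[C@H](O)c1ccc(OCc2ccccc2)c(OCc2ccccc2)c1
F2 | step 12 | [6-bromo-7,3',4'-tri-O-benzyl-epifisetinidol]-(4β→8)-[5,7,3',4'-tetra-O-benzyl-catechin] | c1ccccc1COc1c(Br)cc2c(c1)O[C@H](c1ccc(OCc3ccccc3)c(OCc3ccccc3)c1)[C@H](O)[C@H]2c1c(OCc3ccccc3)cc(OCc3ccccc3)c2c1O[C@H](c1ccc(OCc3ccccc3)c(OCc3ccccc3)c1)[C@@H](O)C2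
F3 | step 12 | [6-bromo-7,3',4'-tri-O-benzyl-epifisetinidol]-(4β→8)-[6-bromo-5,7,3',4'-tetra-O-benzyl-catechin] | c1ccccc1COc1c(Br)cc2c(c1)O[C@H](c1ccc(OCc3ccccc3)c(OCc3ccccc3)c1)[C@H](O)[C@H]2c1c(OCc3ccccc3)c(Br)c(OCc3ccccc3)c2c1O[C@H](c1ccc(OCc3ccccc3)c(OCc3ccccc3)c1)[C@@H](O)C2
F4 | step 12 | [6,8-dibromo-5,7,3',4'-tetra-O-benzyl-epicatechin]-(4β→8)-[6-bromo-7,3',4'-tri-O-benzyl-epifisetinidol]-(4β→8)-[6-bromo-5,7,3',4'-tetra-O-benzyl-catechin] | c1ccccc1COc1c(Br)c(OCc3ccccc3)c2c(c1Br)O[C@H](c1ccc(OCc3ccccc3)c(OCc3ccccc3)c1)[C@H](O)[C@H]2c1c(OCc3ccccc3)c(Br)cc2c1O[C@H](c1ccc(OCc3ccccc3)c(OCc3ccccc3)c1)[C@H](O)[C@H]2c1c(OCc3ccccc3)c(Br)c(OCc3ccccc3)c2c1O[C@H](c1ccc(OCc3ccccc3)c(OCc3ccccc3)c1)[C@@H](O)C2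
F5 | step 6 | (2R,3S)-7-(benzyloxy)-2-[3,4-bis(benzyloxy)phenyl]-3-hydroxy-3,4-dihydro-2H-chromen-4-yl acetate (4β-acetate, 3,4-trans) | c1ccccc1COc1ccc2c(c1)O[C@H](c1ccc(OCc3ccccc3)c(OCc3ccccc3)c1)[C@H](O)[C@H]2OC(C)=O
F6 | step 6 | (2R,3S)-7-(benzyloxy)-2-[3,4-bis(benzyloxy)phenyl]-6-bromo-3-hydroxy-3,4-dihydro-2H-chromen-4-yl acetate (4β-acetate, 3,4-trans) | c1ccccc1COc1c(Br)cc2c(c1)O[C@H](c1ccc(OCc3ccccc3)c(OCc3ccccc3)c1)[C@H](O)[C@H]2OC(C)=O
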